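**Numbering convention.** All bicyclic compounds use benzodioxane numbering: O1, C2 (aryl), C3 (methyl), O4, C4a, C5 (methoxy), C6, C7 (side chain), C8, C8a. Ring A is the fused aromatic ring; ring B is the 3,4,5-trimethoxyphenyl group.

## The problem

Compound 12 is a 2-aryl-3-methyl-1,4-benzodioxane. Ring A carries a methoxy group at C5 and an (E)-propenal chain at C7, and is fused through O1 and O4 to a dioxane ring whose C2 bears ring B and whose C3 bears a methyl group. The two ring oxygens are not equivalent: O4 lies next to the C5 methoxy group and para to the side chain and must end on the methyl-bearing carbon, while O1 must end on the benzylic carbon. C2 and C3 are the only stereocentres, both S and trans to each other. The trans (diequatorial) arrangement is the more stable one, so a fixed C3 can steer C2 under equilibrating conditions, but the absolute configuration must come from a reagent or catalyst because the rest of the molecule is achiral. The enal does not tolerate hydrides, strong nucleophiles or carbene chemistry, and the C2–O1 bond is a benzylic ether of an electron-rich arene that ionises in strong acid; the enal is therefore made last and acidic steps are kept mild. The feature that opens the route is C3: it is bonded to O4, to C2 and to one further carbon, which is the pattern of the carbene carbon of a diazoacetate once the ester is read as a latent methyl group. Its two new bonds can then be made in one operation, first to a phenol oxygen of ring A (O4) and then to the carbonyl carbon of 3,4,5-trimethoxybenzaldehyde (C2), whose oxygen becomes O1. A bromine ortho to that phenol oxygen is then enough to close O1–C8a without breaking a bond at either stereocentre.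

## Retrosynthesis

**12 to 11.** The Cα=Cβ bond of the enal is cut, leading back to aryl aldehyde 11 and a formyl-stabilised phosphorus ylide. Carrying an enal or an acrylate through the route is the neighbouring option, but neither would survive the hydride steps, and an alkene would react with the carbene. Aldehyde 11 is two carbons smaller and free of the most sensitive group. The forward Wittig reaction must be E-selective and stop after one homologation.

**11 to 10.** The ring A aldehyde is masked as a dioxolane. A free aldehyde on ring A would compete with aldehyde 4 as the electrophile in the key step and would be reduced by LiBH4 and LiEt3BH. An ester at C7 could not be told apart from the ethyl ester that has to become the methyl group. The forward step is a mild aqueous acid hydrolysis that must leave the benzylic C2–O1 bond alone.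

**10 to 9.** The aryl–oxygen bond O1–C8a is cut, leading back to bromo alcohol 9. Cutting O1–C2 instead would require substitution at the benzylic stereocentre, with inversion or ionisation. Cutting at the arene leaves the C2–O bond intact, so the configuration set earlier is carried into the ring unchanged. The precursor is acyclic and needs only an ortho bromine, which the starting material already has. The forward reaction is an intramolecular copper-catalysed etherification that forms a six-membered ring.

**9 to 6 (through 8 and 7).** No skeletal bond is cut; the C3 methyl group is traced back through tosylate 8 and diol 7 to the ethyl ester of 6. This is the price of using an acceptor carbene as the C3 synthon. The deoxygenation is placed before ring closure so that only one hydroxyl is present when the aryl bromide is engaged, which removes any competition between six- and seven-membered etherification. The forward steps must distinguish a primary from a secondary benzylic hydroxyl and reduce a primary tosylate without touching the aryl bromide.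

**6 to 2, 3 and 4.** Two bonds are cut at the future C3: C3–O4 to the phenol oxygen of 2 and C2–C3 to the carbonyl carbon of 4. The carbon between them is the diazo carbon of 3. A stepwise alternative (phenol alkylation, then an aldol addition) forms the same bonds but needs a stoichiometric chiral controller. The three-component cut sets both stereocentres in one catalytic step from two purchased compounds and a phenol one step from commerce. The forward reaction must capture the oxonium ylide with the aldehyde before proton transfer and must do so with syn and absolute control.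

**2 to 1.** The dioxolane is removed retrosynthetically to give 5-bromovanillin 1, which supplies the phenol oxygen (O4), the flanking methoxy group (C5), the bromine (C8a) and the C7 carbon in the correct positions.

## Roads not taken

**Alternative 1: oxidative coupling of a propenylphenol with a catechol.** Both dioxane C–O bonds (C3–O4 and C2–O1) are cut, dividing the target into (E)-2,6-dimethoxy-4-(prop-1-enyl)phenol A1 and methyl 5-hydroxyferulate A2. In the forward sense Ag2O oxidises both partners. The catechol oxygen para to the acrylate bonds to the propenyl β-carbon, and the neighbouring hydroxyl adds to the resulting p-quinone methide, giving the trans-benzodioxane acrylate A3 with a free 4-hydroxyl on ring B.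
- Merits: it is the shortest route conceivable (coupling, O-methylation, ester-to-aldehyde adjustment). The ring and both stereocentres form in one flask, the trans relationship is the thermodynamic outcome, and the three-carbon side chain is already present.
- Weak points: a radical and quinone methide coupling carries no chiral information, so A3 is racemic and the single enantiomer would need a resolution that discards half the material. Cross-coupling competes with self-coupling of A1. Which catechol oxygen attacks the β-carbon is governed only by relative phenol acidity.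
- Comparison: in step count and in confidence that the ring forms, this road is better than the chosen plan. The chosen plan sets against it catalytic control of absolute configuration, an unambiguous O4 assignment (the phenol oxygen of 2 is the only nucleophile) and independence from a statistical cross-coupling.

**Alternative 2: ring A from a symmetric cyclohexanedione, aromatised late.** O4–C4a and O1–C8a are cut and ring A is traced back to the symmetric diazodione methyl 4-diazo-3,5-dioxocyclohexane-1-carboxylate A4. The stereocentres are placed in a separately made carbinol, (1S,2S)-1-(tert-butyldimethylsilyloxy)-1-(3,4,5-trimethoxyphenyl)propan-2-ol A5. Forward, Rh2(OAc)4 inserts the carbene carbon of A4 into the O–H of A5 (O4–C4a). Acid then removes the silyl group and condenses the benzylic hydroxyl with one of the two equivalent carbonyls (O1–C8a), giving vinylogous ester A6. Dehydrogenation, O-methylation of the emerging C5 phenol and conversion of the ester into the enal would follow.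
- Merits: both stereocentres come from an asymmetric dihydroxylation of an (E)-propenylarene, which is predictable and highly selective on this substrate type. The symmetry of A4 removes the O1/O4 question, and no bond at a stereocentre is broken.
- Weak points: the benzylic hydroxyl of a 1,2-diol must be silylated selectively. Insertion of a diazodione into a hindered secondary alcohol competes with Wolff rearrangement. The aromatisation must oxidise a cyclohexenone that carries an acid-labile benzylic ether. The sequence is clearly longer, roughly ten steps.
- Comparison: in stereochemical security this road is better than the chosen plan, whose key step is untested. The chosen plan sets against it a shorter sequence, an aromatic ring A that is intact from the start (no dehydrogenation, no late methylation) and the formation of two skeletal bonds and both stereocentres in one step.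

**Alternative 3: branched allyl ether, then iodoetherification.** C3–O4 is cut last, after O1–C2 has been set by an asymmetric allylic etherification. The cyclisation substrate is methyl 4-hydroxy-3-methoxy-5-{[(1R)-1-(3,4,5-trimethoxyphenyl)prop-2-en-1-yl]oxy}benzoate A7. Forward, iodine with NaHCO3 activates the vinyl group and the C4a phenol attacks its internal carbon in a 6-exo closure, giving iodomethyl benzodioxane A8. Reductive removal of iodine gives the methyl group, and the ester is then converted into the enal.
- Merits: every step has close precedent, the C2 centre is set by a well-understood catalyst, and the methyl group is reached in one step from the iodide, against three steps from the ester in the chosen plan.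
- Weak points: C3 is set only by 1,2-induction from C2 in a 6-exo closure, where trans selectivity is not assured. The ether in A7 is both allylic and benzylic to an electron-rich ring and can ionise, eroding enantiopurity. The catechol of ring A must be differentiated so that the correct oxygen is allylated, which costs protecting-group steps. The electron-rich rings may be iodinated.
- Comparison: this road is better in precedent for each individual step. The chosen plan sets against it the joint, catalyst-controlled formation of both stereocentres, an O1/O4 assignment that needs no catechol differentiation, and intermediates that are not prone to ionisation before the ring is closed.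

Key step: step 2

**Assumption.** The sense of induction of the chiral phosphoric acid cannot be predicted for this untested substrate combination. Both enantiomers of the acid are commercially available; the first run shows which is to be used to deliver the drawn configuration.

## Route

Step 1
Reactants: 1 bromovanillin (5-bromovanillin, 3-bromo-4-hydroxy-5-methoxybenzaldehyde)
Product: 2 phenol acetal [2-bromo-4-(1,3-dioxolan-2-yl)-6-methoxyphenol]
Conditions: ethylene glycol (3 equiv), p-TsOH·H2O (cat.), toluene, reflux, Dean–Stark; Et3N quench
Reagents that add atoms: ethylene glycol, OCCO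
Why: Acid-catalysed acetalisation with azeotropic removal of water tolerates the free phenol; the bromine lowers the donor strength of the para oxygen, so the acetal should be stable enough to isolate after a basic quench.

Step 2
Reactants: 2 phenol acetal [2-bromo-4-(1,3-dioxolan-2-yl)-6-methoxyphenol]; 3 ethyl diazoacetate; 4 trimethoxybenzaldehyde (3,4,5-trimethoxybenzaldehyde)
Product: 6 ethyl (2R,3S)-2-[2-bromo-4-(1,3-dioxolan-2-yl)-6-methoxyphenoxy]-3-hydroxy-3-(3,4,5-trimethoxyphenyl)propanoate, via oxonium ylide 5 (not isolated)
Conditions: Rh2(OAc)4 (2 mol %), TRIP [3,3'-bis(2,4,6-triisopropylphenyl)-1,1'-binaphthyl-2,2'-diyl hydrogen phosphate] (10 mol %) as the enantiomer that leads to (2R,3S)-6, 4 Å MS, CH2Cl2, −20 °C; 4 (1.5 equiv) present, 3 (1.5 equiv) added by syringe pump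
Reagents that add atoms: none
Why: Proposed new method: Rh2(OAc)4 decomposes 3 to an electrophilic rhodium carbene, the phenol oxygen of 2 adds to it (C3–O4 in benzodioxane numbering) to give the protic oxonium ylide 5, and 5 or its enol tautomer adds to aldehyde 4 held on the chiral phosphoric acid (C2–C3) before the 1,2-proton shift that would end in plain O–H insertion; the closest known reaction type is the dirhodium and chiral phosphoric acid co-catalysed three-component coupling of aryl diazoacetates with alcohols and imines or aldehydes through trapped oxonium ylides, which has not been shown for an acceptor-only diazoacetate combined with a phenol and an alkoxy-substituted benzaldehyde. No ring is closed. Both stereocentres arise in the C–C bond formation and neither substrate carries a stereocentre, so both are catalyst-controlled: the phosphoric acid is expected to bridge the aldehyde carbonyl and the O–H of the ylide or enol in a cyclic hydrogen-bonded array, fixing the aldehyde face (carbinol carbon, S) and the nucleophile face (aryloxy carbon, R) and hence the syn arrangement of OH and OAr in the extended chain. The step needs chemoselectivity (trapping over O–H insertion, over carbonyl ylide formation with 4 and over carbene dimerisation), diastereoselectivity and enantioselectivity. Chemoselectivity is helped by slow addition of 3 to an excess of 4 at low temperature, by the high O–H reactivity of the acidic phenol towards the carbene, and by the fact that 4 is less deactivated than its methoxy count suggests, since the 4-methoxy group is twisted out of conjugation by its neighbours and the 3- and 5-methoxy groups are inductively withdrawing. The dioxolane removes the ring A aldehyde as a competing electrophile and the aryl bromide is inert to the carbene, so the substrates offer one nucleophilic and one electrophilic site. Nothing in the substrates secures the stereochemical outcome, which rests on the catalyst alone and is the reason this step is treated as the main risk.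

Step 3
Reactants: 6 ethyl (2R,3S)-2-[2-bromo-4-(1,3-dioxolan-2-yl)-6-methoxyphenoxy]-3-hydroxy-3-(3,4,5-trimethoxyphenyl)propanoate
Product: 7 (1S,2S)-2-[2-bromo-4-(1,3-dioxolan-2-yl)-6-methoxyphenoxy]-1-(3,4,5-trimethoxyphenyl)propane-1,3-diol
Conditions: LiBH4 (2 equiv), THF, 0 °C to rt; aq. NH4Cl
Reagents that add atoms: none
Why: LiBH4 reduces the activated α-aryloxy ester to the primary alcohol and leaves the aryl bromide and the dioxolane untouched. No bond at either stereocentre is broken, and the low temperature and weakly basic medium should avoid retro-aldol cleavage and epimerisation at the α-carbon.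

Step 4
Reactants: 7 (1S,2S)-2-[2-bromo-4-(1,3-dioxolan-2-yl)-6-methoxyphenoxy]-1-(3,4,5-trimethoxyphenyl)propane-1,3-diol
Product: 8 (2S,3S)-2-[2-bromo-4-(1,3-dioxolan-2-yl)-6-methoxyphenoxy]-3-hydroxy-3-(3,4,5-trimethoxyphenyl)propyl 4-methylbenzenesulfonate
Conditions: TsCl (1.1 equiv), pyridine, CH2Cl2, 0 °C
Reagents that add atoms: p-toluenesulfonyl chloride (TsCl), Cc1ccc(cc1)S(=O)(=O)Cl
Why: Selective sulfonylation of the unhindered primary hydroxyl; the secondary benzylic hydroxyl is flanked by ring B and the aryloxy-bearing carbon and should react much more slowly at 0 °C.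

Step 5
Reactants: 8 (2S,3S)-2-[2-bromo-4-(1,3-dioxolan-2-yl)-6-methoxyphenoxy]-3-hydroxy-3-(3,4,5-trimethoxyphenyl)propyl 4-methylbenzenesulfonate
Product: 9 (1S,2S)-2-[2-bromo-4-(1,3-dioxolan-2-yl)-6-methoxyphenoxy]-1-(3,4,5-trimethoxyphenyl)propan-1-ol
Conditions: LiEt3BH (3 equiv), THF, 0 °C
Reagents that add atoms: none
Why: SN2 displacement of the primary tosylate by hydride gives the methyl group; the first equivalent is consumed by the free hydroxyl. Aryl bromide, acetal and both stereocentres are not affected by this reagent at 0 °C.

Step 6
Reactants: 9 (1S,2S)-2-[2-bromo-4-(1,3-dioxolan-2-yl)-6-methoxyphenoxy]-1-(3,4,5-trimethoxyphenyl)propan-1-ol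
Product: 10 (2S,3S)-7-(1,3-dioxolan-2-yl)-5-methoxy-3-methyl-2-(3,4,5-trimethoxyphenyl)-2,3-dihydro-1,4-benzodioxine
Conditions: CuI (10 mol %), 1,10-phenanthroline (20 mol %), Cs2CO3 (2 equiv), toluene, 110 °C
Reagents that add atoms: none
Why: Intramolecular Ullmann-type C–O coupling of the secondary alkoxide with the ortho aryl bromide closes the six-membered ring at O1–C8a. The carbinol C–O bond is not broken, so C2 keeps its configuration and the (1S,2S) alcohol gives the trans (2S,3S) benzodioxane.

Step 7
Reactants: 10 (2S,3S)-7-(1,3-dioxolan-2-yl)-5-methoxy-3-methyl-2-(3,4,5-trimethoxyphenyl)-2,3-dihydro-1,4-benzodioxine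
Product: 11 (2S,3S)-5-methoxy-3-methyl-2-(3,4,5-trimethoxyphenyl)-2,3-dihydro-1,4-benzodioxine-7-carbaldehyde
Conditions: 1 M aq. HCl, THF, rt
Reagents that add atoms: water, O
Why: Mild aqueous acid hydrolysis of the aryl dioxolane; the benzodioxane ethers are stable to dilute acid at room temperature. Should any ionisation at C2 occur, reclosure favours the trans isomer and C3 is not involved.

Step 8
Reactants: 11 (2S,3S)-5-methoxy-3-methyl-2-(3,4,5-trimethoxyphenyl)-2,3-dihydro-1,4-benzodioxine-7-carbaldehyde
Product: 12 (E)-3-[(2S,3S)-5-methoxy-3-methyl-2-(3,4,5-trimethoxyphenyl)-2,3-dihydro-1,4-benzodioxin-7-yl]prop-2-enal (CNP0258373.1)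
Conditions: Ph3P=CHCHO (1.2 equiv), toluene, 80 °C
Reagents that add atoms: (triphenylphosphoranylidene)acetaldehyde (Ph3P=CHCHO), O=CC=P(c1ccccc1)(c1ccccc1)c1ccccc1
Why: Wittig reaction of an aryl aldehyde with the formyl-stabilised ylide gives the (E)-enal directly. The neutral conditions do not affect the benzodioxane or its stereocentres.

## Compound list

1 | 5-bromovanillin (3-bromo-4-hydroxy-5-methoxybenzaldehyde) | COc1cc(C=O)cc(Br)c1O | starting material
2 | 2-bromo-4-(1,3-dioxolan-2-yl)-6-methoxyphenol | COc1cc(C2OCCO2)cc(Br)c1O | intermediate
3 | ethyl diazoacetate | CCOC(=O)C=[N+]=[N-] | starting material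
4 | 3,4,5-trimethoxybenzaldehyde | COc1cc(C=O)cc(OC)c1OC | starting material
5 | protic oxonium ylide from 2 and the carbene of 3, [2-bromo-4-(1,3-dioxolan-2-yl)-6-methoxyphenyl](2-ethoxy-2-oxoethan-1-id-1-yl)oxonium (drawn metal-free; not isolated) | CCOC(=O)[CH-][OH+]c1c(Br)cc(C2OCCO2)cc1OC | intermediate
6 | ethyl (2R,3S)-2-[2-bromo-4-(1,3-dioxolan-2-yl)-6-methoxyphenoxy]-3-hydroxy-3-(3,4,5-trimethoxyphenyl)propanoate | COc1cc([C@H](O)[C@H](C(=O)OCC)Oc2c(Br)cc(C3OCCO3)cc2OC)cc(OC)c1OC | intermediate
7 | (1S,2S)-2-[2-bromo-4-(1,3-dioxolan-2-yl)-6-methoxyphenoxy]-1-(3,4,5-trimethoxyphenyl)propane-1,3-diol | COc1cc([C@H](O)[C@H](CO)Oc2c(Br)cc(C3OCCO3)cc2OC)cc(OC)c1OC | intermediate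
8 | (2S,3S)-2-[2-bromo-4-(1,3-dioxolan-2-yl)-6-methoxyphenoxy]-3-hydroxy-3-(3,4,5-trimethoxyphenyl)propyl 4-methylbenzenesulfonate | COc1cc([C@H](O)[C@H](COS(=O)(=O)c4ccc(C)cc4)Oc2c(Br)cc(C3OCCO3)cc2OC)cc(OC)c1OC | intermediate
9 | (1S,2S)-2-[2-bromo-4-(1,3-dioxolan-2-yl)-6-methoxyphenoxy]-1-(3,4,5-trimethoxyphenyl)propan-1-ol | COc1cc([C@H](O)[C@H](C)Oc2c(Br)cc(C3OCCO3)cc2OC)cc(OC)c1OC | intermediate
10 | (2S,3S)-7-(1,3-dioxolan-2-yl)-5-methoxy-3-methyl-2-(3,4,5-trimethoxyphenyl)-2,3-dihydro-1,4-benzodioxine | COc1cc([C@@H]2Oc3cc(C4OCCO4)cc(OC)c3O[C@H]2C)cc(OC)c1OC | intermediate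
11 | (2S,3S)-5-methoxy-3-methyl-2-(3,4,5-trimethoxyphenyl)-2,3-dihydro-1,4-benzodioxine-7-carbaldehyde | COc1cc([C@@H]2Oc3cc(C=O)cc(OC)c3O[C@H]2C)cc(OC)c1OC | intermediate
12 | (E)-3-[(2S,3S)-5-methoxy-3-methyl-2-(3,4,5-trimethoxyphenyl)-2,3-dihydro-1,4-benzodioxin-7-yl]prop-2-enal | COc1cc([C@@H]2Oc3cc(/C=C/C=O)cc(OC)c3O[C@H]2C)cc(OC)c1OC | target

## Step count and risk assessment

Total: 8 steps. Longest linear sequence: 8 steps, from 1 to 12; compounds 3 and 4 are used as purchased.

**Step 2 (key step, proposed new method).**
- What may go wrong: proton transfer within the ylide (formal O–H insertion) may outrun capture by the only moderately electrophilic aldehyde. Facial and syn/anti control by the acid may be poor, because an acceptor-only carbene gives a short-lived, weakly organised ylide. The carbene may be diverted to a carbonyl ylide with 4. The acid may open the dioxolane to an oxocarbenium ion that itself traps the ylide.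
- Adjustments within the idea: a more acidic chiral N-triflyl phosphoramide, or a bulkier ester on the diazo compound.
- Fallback by known chemistry, from 2 back to 7:
  - Phenol 2 is alkylated with commercially available (R)-4-benzyl-3-(chloroacetyl)oxazolidin-2-one (K2CO3, NaI, acetone) to give the aryloxyacetyl imide (R)-4-benzyl-3-{2-[2-bromo-4-(1,3-dioxolan-2-yl)-6-methoxyphenoxy]acetyl}oxazolidin-2-one F1.
  - Its dibutylboron enolate (Bu2BOTf, i-Pr2NEt, CH2Cl2, −78 °C) adds to aldehyde 4 in an Evans syn glycolate aldol reaction to give (R)-4-benzyl-3-{(2R,3S)-2-[2-bromo-4-(1,3-dioxolan-2-yl)-6-methoxyphenoxy]-3-hydroxy-3-(3,4,5-trimethoxyphenyl)propanoyl}oxazolidin-2-one F2, which has the same spatial arrangement as 6.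
  - LiBH4 in THF then removes the auxiliary reductively and gives diol 7 directly, by-passing 6 and step 3.

**Step 5.**
- What may go wrong: the lithium alkoxide formed from the free benzylic hydroxyl may displace the neighbouring tosylate (oxetane closure) or trigger a Grob-type fragmentation faster than hydride reaches the β-branched primary carbon.
- Fallback, from 8 back to 9:
  - The hydroxyl is silylated (TESCl, imidazole, DMF) to give (2S,3S)-2-[2-bromo-4-(1,3-dioxolan-2-yl)-6-methoxyphenoxy]-3-(triethylsilyloxy)-3-(3,4,5-trimethoxyphenyl)propyl 4-methylbenzenesulfonate F3.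
  - LiEt3BH reduces the tosylate to give {[(1S,2S)-2-[2-bromo-4-(1,3-dioxolan-2-yl)-6-methoxyphenoxy]-1-(3,4,5-trimethoxyphenyl)propyl]oxy}triethylsilane F4.
  - TBAF in THF removes the silyl group and returns alcohol 9.

**Step 6.**
- What may go wrong: oxidative addition of copper into the electron-rich, ortho-alkoxy aryl bromide may be slow, so that hydrodebromination and oxidation of the benzylic alkoxide to the ketone compete with ring closure.
- Fallback, from 9 back to 11. It forms O1–C2 instead of O1–C8a:
  - Miyaura borylation of 9 (B2pin2, Pd(dppf)Cl2, KOAc, dioxane, 90 °C) gives (1S,2S)-2-[4-(1,3-dioxolan-2-yl)-2-methoxy-6-(4,4,5,5-tetramethyl-1,3,2-dioxaborolan-2-yl)phenoxy]-1-(3,4,5-trimethoxyphenyl)propan-1-ol F5.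
  - Oxidation (H2O2, NaOH, THF) gives the phenol (1S,2S)-2-[4-(1,3-dioxolan-2-yl)-2-hydroxy-6-methoxyphenoxy]-1-(3,4,5-trimethoxyphenyl)propan-1-ol F6.
  - p-TsOH·H2O in toluene at 60 °C ionises the benzylic alcohol. The phenol captures the cation to give the more stable trans ring, with C3 fixing the absolute configuration, and the water released hydrolyses the dioxolane, so the sequence re-enters at aldehyde 11.
  - Because this closure is stereoconvergent at C2, it would also rescue a poor syn/anti ratio from step 2, provided the aryloxy-bearing centre is formed with high enantiopurity.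

**Step 8.**
- What may go wrong: the product enal may undergo a second olefination (dienal formation), and the electron-rich aryl aldehyde may react slowly with the stabilised ylide.
- Fallback, from 11 back to 12, by homologation at the ester oxidation level:
  - Horner–Wadsworth–Emmons reaction with triethyl phosphonoacetate (NaH, THF) gives ethyl (E)-3-[(2S,3S)-5-methoxy-3-methyl-2-(3,4,5-trimethoxyphenyl)-2,3-dihydro-1,4-benzodioxin-7-yl]prop-2-enoate F7.
  - i-Bu2AlH (CH2Cl2, −78 °C) gives (E)-3-[(2S,3S)-5-methoxy-3-methyl-2-(3,4,5-trimethoxyphenyl)-2,3-dihydro-1,4-benzodioxin-7-yl]prop-2-en-1-ol F8.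
  - MnO2 in CH2Cl2 oxidises the allylic alcohol to 12.

## Further compounds

F1 | step 2 | (R)-4-benzyl-3-{2-[2-bromo-4-(1,3-dioxolan-2-yl)-6-methoxyphenoxy]acetyl}oxazolidin-2-one | COc1cc(C2OCCO2)cc(Br)c1OCC(=O)N1C(=O)OC[C@H]1Cc1ccccc1
F2 | step 2 | (R)-4-benzyl-3-{(2R,3S)-2-[2-bromo-4-(1,3-dioxolan-2-yl)-6-methoxyphenoxy]-3-hydroxy-3-(3,4,5-trimethoxyphenyl)propanoyl}oxazolidin-2-one | COc1cc([C@H](O)[C@H](C(=O)N4C(=O)OC[C@H]4Cc5ccccc5)Oc2c(Br)cc(C3OCCO3)cc2OC)cc(OC)c1OC
F3 | step 5 | (2S,3S)-2-[2-bromo-4-(1,3-dioxolan-2-yl)-6-methoxyphenoxy]-3-(triethylsilyloxy)-3-(3,4,5-trimethoxyphenyl)propyl 4-methylbenzenesulfonate | COc1cc([C@H](O[Si](CC)(CC)CC)[C@H](COS(=O)(=O)c4ccc(C)cc4)Oc2c(Br)cc(C3OCCO3)cc2OC)cc(OC)c1OC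
F4 | step 5 | {[(1S,2S)-2-[2-bromo-4-(1,3-dioxolan-2-yl)-6-methoxyphenoxy]-1-(3,4,5-trimethoxyphenyl)propyl]oxy}triethylsilane | COc1cc([C@H](O[Si](CC)(CC)CC)[C@H](C)Oc2c(Br)cc(C3OCCO3)cc2OC)cc(OC)c1OC
F5 | step 6 | (1S,2S)-2-[4-(1,3-dioxolan-2-yl)-2-methoxy-6-(4,4,5,5-tetramethyl-1,3,2-dioxaborolan-2-yl)phenoxy]-1-(3,4,5-trimethoxyphenyl)propan-1-ol | COc1cc([C@H](O)[C@H](C)Oc2c(B4OC(C)(C)C(C)(C)O4)cc(C3OCCO3)cc2OC)cc(OC)c1OC
F6 | step 6 | (1S,2S)-2-[4-(1,3-dioxolan-2-yl)-2-hydroxy-6-methoxyphenoxy]-1-(3,4,5-trimethoxyphenyl)propan-1-ol | COc1cc([C@H](O)[C@H](C)Oc2c(O)cc(C3OCCO3)cc2OC)cc(OC)c1OC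
F7 | step 8 | ethyl (E)-3-[(2S,3S)-5-methoxy-3-methyl-2-(3,4,5-trimethoxyphenyl)-2,3-dihydro-1,4-benzodioxin-7-yl]prop-2-enoate | COc1cc([C@@H]2Oc3cc(/C=C/C(=O)OCC)cc(OC)c3O[C@H]2C)cc(OC)c1OC
F8 | step 8 | (E)-3-[(2S,3S)-5-methoxy-3-methyl-2-(3,4,5-trimethoxyphenyl)-2,3-dihydro-1,4-benzodioxin-7-yl]prop-2-en-1-ol | COc1cc([C@@H]2Oc3cc(/C=C/CO)cc(OC)c3O[C@H]2C)cc(OC)c1OC
A1 | alternative 1 | (E)-2,6-dimethoxy-4-(prop-1-enyl)phenol | C/C=C/c1cc(OC)c(O)c(OC)c1
A2 | alternative 1 | methyl 5-hydroxyferulate [methyl (E)-3-(3,4-dihydroxy-5-methoxyphenyl)prop-2-enoate] | COC(=O)/C=C/c1cc(O)c(O)c(OC)c1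
A3 | alternative 1 | methyl (E)-3-[trans-2-(4-hydroxy-3,5-dimethoxyphenyl)-5-methoxy-3-methyl-1,4-benzodioxan-7-yl]acrylate (racemic; (2S,3S) enantiomer drawn) | COc1cc([C@@H]2Oc3cc(/C=C/C(=O)OC)cc(OC)c3O[C@H]2C)cc(OC)c1O
A4 | alternative 2 | methyl 4-diazo-3,5-dioxocyclohexane-1-carboxylate | COC(=O)C1CC(=O)C(=[N+]=[N-])C(=O)C1
A5 | alternative 2 | (1S,2S)-1-(tert-butyldimethylsilyloxy)-1-(3,4,5-trimethoxyphenyl)propan-2-ol | COc1cc([C@H](O[Si](C)(C)C(C)(C)C)[C@H](C)O)cc(OC)c1OC
A6 | alternative 2 | methyl (2S,3S)-3-methyl-5-oxo-2-(3,4,5-trimethoxyphenyl)-2,3,5,6,7,8-hexahydro-1,4-benzodioxine-7-carboxylate (epimer mixture at C7) | COc1cc([C@@H]2OC3=C(O[C@H]2C)C(=O)CC(C(=O)OC)C3)cc(OC)c1OC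
A7 | alternative 3 | methyl 4-hydroxy-3-methoxy-5-{[(1R)-1-(3,4,5-trimethoxyphenyl)prop-2-en-1-yl]oxy}benzoate | COc1cc([C@@H](C=C)Oc3cc(C(=O)OC)cc(OC)c3O)cc(OC)c1OC
A8 | alternative 3 | methyl (2S,3R)-3-(iodomethyl)-5-methoxy-2-(3,4,5-trimethoxyphenyl)-1,4-benzodioxane-7-carboxylate | COc1cc([C@@H]2Oc3cc(C(=O)OC)cc(OC)c3O[C@H]2CI)cc(OC)c1OC
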